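**Retrosynthetic overview**

- Numbering: ring A is the benzene ring (C4a, C5–C8, C8a). Ring B is the pyranone (C1, O2, C3, C4). The side chain is C1'–C4'. Ring C is the oxolane (2R,3S,5S; 2,5-cis, 2,3-trans). The last step only removes two phenolic acetates.
- Key disconnection: C3–C1' and O2–C3 are made in one palladium-catalysed operation, a tandem Stille coupling/heterocyclisation. The partners are a methyl 2-(2,2-dibromoethenyl)benzoate (ring A with C1, C4 and C3) and an (E,E)-dienylstannane that carries ring C.
- Enabling feature: C3 of ring B is an sp2 carbon at the carboxylic acid oxidation level (bonded to O2, doubly to C4, and to C1'), so it can be carried as the CBr2 end of the C4=C3 alkene ortho to the C1 ester on ring A. The C–Br bond trans to ring A is open for C–C coupling, and the one cis to ring A lies beside the C1 carbonyl oxygen and serves for ring closure.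
- Fragments: the ring A piece comes from methyl orsellinate by chlorination at C5, acetylation, oxidation of the methyl group (C4) to the aldehyde and dibromoolefination. The ring C piece comes from 2-deoxy-D-ribose, whose C3 and C4 become oxolane C3 and C2; the C5 methyl centre is set by MeLi addition to the lactone and hydride delivery to the oxocarbenium ion, and the diene by Wittig and stannyl-Takai olefinations.
- Order of rings: A is bought, C is closed first (lactone, step 7, kept to the end), and B is closed last (step 15).

Key step: step 15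

Remark: 2-deoxy-D-ribose is drawn in its open-chain form, and the methyl hemiketal is carried on as a mixture of anomers.

**Route**

Step 1
Reactants: 1 methyl 2,4-dihydroxy-6-methylbenzoate (methyl orsellinate)
Product: 2 methyl 3-chloro-4,6-dihydroxy-2-methylbenzoate
Conditions: SO2Cl2 (1.0 equiv), Et2O, 0 °C
Reagents that add atoms: sulfuryl chloride, O=S(=O)(Cl)Cl
Why: Electrophilic aromatic chlorination, in which the free ring position next to the methyl group (ortho to the free 4-OH, para to the ester-chelated 2-OH) is expected to react first, as in closely related 6-alkylresorcylates, while one equivalent of reagent at low temperature limits dichlorination.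

Step 2
Reactants: 2 methyl 3-chloro-4,6-dihydroxy-2-methylbenzoate
Product: 3 methyl 4,6-diacetoxy-3-chloro-2-methylbenzoate
Conditions: Ac2O, pyridine, DMAP (cat.), CH2Cl2, rt
Reagents that add atoms: acetic anhydride, CC(=O)OC(C)=O
Why: DMAP-catalysed O-acetylation masks both phenols and deactivates ring A for the radical bromination that follows.

Step 3
Reactants: 3 methyl 4,6-diacetoxy-3-chloro-2-methylbenzoate
Product: 4 methyl 4,6-diacetoxy-2-(bromomethyl)-3-chlorobenzoate
Conditions: NBS (1.1 equiv), AIBN (cat.), PhCF3, 85 °C
Reagents that add atoms: N-bromosuccinimide, O=C1CCC(=O)N1Br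
Why: Wohl–Ziegler bromination, in which the only benzylic C–H bonds are those of the methyl group and the electron-poor diacetoxy ring should resist ionic nuclear bromination.

Step 4
Reactants: 4 methyl 4,6-diacetoxy-2-(bromomethyl)-3-chlorobenzoate
Product: 5 methyl 4,6-diacetoxy-3-chloro-2-formylbenzoate
Conditions: NMO (4 equiv), 4 Å molecular sieves, MeCN, rt
Reagents that add atoms: N-methylmorpholine N-oxide, C[N+]1([O-])CCOCC1
Why: Kornblum-type oxidation with an amine N-oxide, in which SN2 displacement of bromide by the N-oxide oxygen and N–O fragmentation stop at the aldehyde under neutral, anhydrous conditions that spare the aryl acetates and the methyl ester.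

Step 5
Reactants: 5 methyl 4,6-diacetoxy-3-chloro-2-formylbenzoate
Product: 6 methyl 4,6-diacetoxy-3-chloro-2-(2,2-dibromoethenyl)benzoate
Conditions: CBr4 (2 equiv), PPh3 (4 equiv), CH2Cl2, 0 °C
Reagents that add atoms: carbon tetrabromide, BrC(Br)(Br)Br
Why: Ramirez dibromoolefination (first stage of the Corey–Fuchs sequence), a Wittig reaction of Ph3P=CBr2 that tolerates esters and installs C3 as the CBr2 carbon.

Step 6
Reactants: 7 dibromomethane; 8 tributyltin chloride
Product: 10 (dibromomethyl)tributylstannane, via dibromomethyllithium 9 (not isolated)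
Conditions: LiN(iPr)2 (LDA), THF/Et2O, −95 °C; then 8, −95 °C to rt
Reagents that add atoms: none
Why: Deprotonation of CH2Br2 gives the carbenoid 9, which persists only at very low temperature and is captured by nucleophilic substitution at tin.

Step 7
Reactants: 11 2-deoxy-D-ribose
Product: 12 2-deoxy-D-ribono-1,4-lactone, (4S,5R)-4-hydroxy-5-(hydroxymethyl)oxolan-2-one
Conditions: Br2, H2O, rt
Reagents that add atoms: none
Why: Bromine-water oxidation of the aldose hemiacetal to the aldono-1,4-lactone closes ring C and leaves both stereocentres (future C3 and C2 of ring C) untouched.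

Step 8
Reactants: 12 2-deoxy-D-ribono-1,4-lactone
Product: 13 (4S,5R)-4-(tert-butyldimethylsilyloxy)-5-[(tert-butyldimethylsilyloxy)methyl]oxolan-2-one
Conditions: TBSCl (2.5 equiv), imidazole, DMF, rt
Reagents that add atoms: tert-butyldimethylsilyl chloride, CC(C)(C)[Si](C)(C)Cl
Why: Imidazole-promoted silylation of the primary and the secondary hydroxyl group is mild enough to avoid β-elimination in the lactone.

Step 9
Reactants: 13 bis-silylated lactone
Product: 14 (4S,5R)-4-(tert-butyldimethylsilyloxy)-5-[(tert-butyldimethylsilyloxy)methyl]-2-methyloxolan-2-ol (anomeric mixture)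
Conditions: MeLi (1.1 equiv), THF, −78 °C; then aq NH4Cl
Reagents that add atoms: methyllithium, [Li]C
Why: 1,2-Addition of an organolithium to a lactone, in which the tetrahedral lithium alkoxide persists at −78 °C so that only one methyl group is added and fast addition outruns enolisation and β-elimination.

Step 10
Reactants: 14 methyl hemiketal
Product: 16 (2R,3S,5S)-3-(tert-butyldimethylsilyloxy)-2-[(tert-butyldimethylsilyloxy)methyl]-5-methyloxolane, via oxocarbenium ion 15 (not isolated)
Conditions: Et3SiH (3 equiv), BF3·OEt2 (1.5 equiv), CH2Cl2, −78 °C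
Reagents that add atoms: none
Why: Ionic silane reduction of a hemiketal, in which BF3 ionises 14 to 15 and, by the inside-attack model for five-membered oxocarbenium ions with a pseudoaxial C3 silyloxy group, hydride is delivered cis to that group, which places the methyl group cis to the C2 side chain and sets C5 as S, as is usual for β-C-glycosides of 2-deoxyribose.

Step 11
Reactants: 16 bis-silyl ether
Product: 17 [(2R,3S,5S)-3-(tert-butyldimethylsilyloxy)-5-methyloxolan-2-yl]methanol
Conditions: TFA/H2O/THF (1:1:4), 0 °C
Reagents that add atoms: none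
Why: Acid-catalysed solvolysis tells the two silyl ethers apart by steric hindrance, so the primary one is cleaved first, a standard operation in nucleoside chemistry.

Step 12
Reactants: 17 primary alcohol
Product: 19 (E)-3-[(2R,3S,5S)-3-(tert-butyldimethylsilyloxy)-5-methyloxolan-2-yl]prop-2-enal, via oxolane-2-carbaldehyde 18 (not isolated)
Conditions: Dess–Martin periodinane (1.1 equiv), CH2Cl2, 0 °C to rt; then Ph3P=CHCHO (2 equiv), rt to 40 °C
Reagents that add atoms: (triphenylphosphoranylidene)acetaldehyde, O=CC=P(c1ccccc1)(c1ccccc1)c1ccccc1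
Why: Dess–Martin oxidation followed in the same flask by an E-selective Wittig reaction with a stabilised ylide, so that aldehyde 18 is trapped before epimerisation at C2 or β-elimination of the silyloxy group can set in.

Step 13
Reactants: 19 enal; 10 (dibromomethyl)tributylstannane
Product: 20 (2R,3S,5S)-3-(tert-butyldimethylsilyloxy)-5-methyl-2-[(1E,3E)-4-(tributylstannyl)buta-1,3-dien-1-yl]oxolane
Conditions: 10 (2 equiv), CrCl2 (10 equiv), LiI (4 equiv), THF/DMF, rt, dark
Reagents that add atoms: none
Why: Takai-type olefination with a stannyl gem-dihalide, in which divalent chromium turns the dihalide (after Br/I exchange by LiI) into a gem-dichromium reagent that adds 1,2 to the enal and eliminates to the E-alkenylstannane, with the silyl ether inert.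

Step 14
Reactants: 20 silylated dienylstannane
Product: 21 (2R,3S,5S)-5-methyl-2-[(1E,3E)-4-(tributylstannyl)buta-1,3-dien-1-yl]oxolan-3-ol
Conditions: TBAF, THF, 0 °C to rt
Reagents that add atoms: none
Why: Fluoride-induced desilylation, to which the alkenyl–tin bond and the diene are inert.

Step 15
Reactants: 6 methyl 4,6-diacetoxy-3-chloro-2-(2,2-dibromoethenyl)benzoate; 21 (2R,3S,5S)-5-methyl-2-[(1E,3E)-4-(tributylstannyl)buta-1,3-dien-1-yl]oxolan-3-ol
Product: 23 5-chloro-3-[(1E,3E)-4-[(2R,3S,5S)-3-hydroxy-5-methyloxolan-2-yl]buta-1,3-dien-1-yl]-1-oxo-1H-isochromene-6,8-diyl diacetate, via Z-bromotriene 22 (not isolated)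
Conditions: Pd2(dba)3 (5 mol %), tri(2-furyl)phosphine (30 mol %), toluene, 100 °C, 6 and 21 equimolar
Reagents that add atoms: none
Why: The reaction type is the known tandem Stille coupling/heterocyclisation of methyl 2-(2,2-dibromoethenyl)benzoates with organostannanes, used here with a dienylstannane. Zerovalent palladium inserts first into the C–Br bond trans to ring A, transmetalation with 21 and reductive elimination form C3–C1' with retention of both alkene geometries and give 22; a second oxidative addition into the remaining C–Br bond, cis to ring A, puts divalent palladium on C3 next to the C1 ester. Ring B closes when the ester carbonyl oxygen bonds to C3 (C–O reductive elimination from a seven-membered O-chelated vinylpalladium species, formally a 6-endo closure that keeps C3=C4 inside the ring), and bromide takes the methyl group off the resulting oxonium ion as MeBr, which makes the closure irreversible. No stereocentre is formed: the three centres of ring C are remote spectators and the 1'E,3'E geometry is carried over from 21. The step needs trans before cis C–Br (steric, reinforced by the 2,6-disubstituted ring A), alkenyl C–Br over the hindered aryl C–Cl at C5 (inert to this weakly donating phosphine system), and cyclisation over a second Stille coupling or loss of HBr (intramolecular trap, equimolar 21, no base, non-polar solvent). The free hydroxyl group of ring C and the aryl acetates are inert under these neutral conditions.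

Step 16
Reactants: 23 diacetate
Product: 24 5-chloro-6,8-dihydroxy-3-[(1E,3E)-4-[(2R,3S,5S)-3-hydroxy-5-methyloxolan-2-yl]buta-1,3-dien-1-yl]-1H-isochromen-1-one (CNP0086741.1)
Conditions: Et3N (5 equiv), MeOH, 0 °C to rt; then pH 6 phosphate buffer
Reagents that add atoms: none
Why: Amine-catalysed methanolysis (transesterification) of the two aryl acetates, which are far better acyl donors than the phenoxide-deactivated lactone of ring B, and no acid is used, so the dienylic C2–O bond of ring C is not ionised.

**Compound list**

1 | methyl 2,4-dihydroxy-6-methylbenzoate (methyl orsellinate) | COC(=O)c1c(C)cc(O)cc1O | starting material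
2 | methyl 3-chloro-4,6-dihydroxy-2-methylbenzoate | COC(=O)c1c(C)c(Cl)c(O)cc1O | intermediate
3 | methyl 4,6-diacetoxy-3-chloro-2-methylbenzoate | COC(=O)c1c(C)c(Cl)c(OC(C)=O)cc1OC(C)=O | intermediate
4 | methyl 4,6-diacetoxy-2-(bromomethyl)-3-chlorobenzoate | COC(=O)c1c(CBr)c(Cl)c(OC(C)=O)cc1OC(C)=O | intermediate
5 | methyl 4,6-diacetoxy-3-chloro-2-formylbenzoate | COC(=O)c1c(C=O)c(Cl)c(OC(C)=O)cc1OC(C)=O | intermediate
6 | methyl 4,6-diacetoxy-3-chloro-2-(2,2-dibromoethenyl)benzoate | COC(=O)c1c(C=C(Br)Br)c(Cl)c(OC(C)=O)cc1OC(C)=O | intermediate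
7 | dibromomethane | BrCBr | starting material
8 | tributyltin chloride | CCCC[Sn](Cl)(CCCC)CCCC | starting material
9 | dibromomethyllithium (not isolated) | [Li]C(Br)Br | intermediate
10 | (dibromomethyl)tributylstannane | CCCC[Sn](CCCC)(CCCC)C(Br)Br | intermediate
11 | 2-deoxy-D-ribose (open-chain form) | O=CC[C@H](O)[C@H](O)CO | starting material
12 | 2-deoxy-D-ribono-1,4-lactone | O=C1C[C@H](O)[C@@H](CO)O1 | intermediate
13 | (4S,5R)-4-(tert-butyldimethylsilyloxy)-5-[(tert-butyldimethylsilyloxy)methyl]oxolan-2-one | O=C1C[C@H](O[Si](C)(C)C(C)(C)C)[C@@H](CO[Si](C)(C)C(C)(C)C)O1 | intermediate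
14 | (4S,5R)-4-(tert-butyldimethylsilyloxy)-5-[(tert-butyldimethylsilyloxy)methyl]-2-methyloxolan-2-ol (anomeric mixture) | CC1(O)C[C@H](O[Si](C)(C)C(C)(C)C)[C@@H](CO[Si](C)(C)C(C)(C)C)O1 | intermediate
15 | methyl-substituted cyclic oxocarbenium ion (not isolated) | CC1=[O+][C@H](CO[Si](C)(C)C(C)(C)C)[C@@H](O[Si](C)(C)C(C)(C)C)C1 | intermediate
16 | (2R,3S,5S)-3-(tert-butyldimethylsilyloxy)-2-[(tert-butyldimethylsilyloxy)methyl]-5-methyloxolane | C[C@H]1C[C@H](O[Si](C)(C)C(C)(C)C)[C@@H](CO[Si](C)(C)C(C)(C)C)O1 | intermediate
17 | [(2R,3S,5S)-3-(tert-butyldimethylsilyloxy)-5-methyloxolan-2-yl]methanol | C[C@H]1C[C@H](O[Si](C)(C)C(C)(C)C)[C@@H](CO)O1 | intermediate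
18 | (2S,3S,5S)-3-(tert-butyldimethylsilyloxy)-5-methyloxolane-2-carbaldehyde (not isolated) | C[C@H]1C[C@H](O[Si](C)(C)C(C)(C)C)[C@@H](C=O)O1 | intermediate
19 | (E)-3-[(2R,3S,5S)-3-(tert-butyldimethylsilyloxy)-5-methyloxolan-2-yl]prop-2-enal | C[C@H]1C[C@H](O[Si](C)(C)C(C)(C)C)[C@@H](/C=C/C=O)O1 | intermediate
20 | (2R,3S,5S)-3-(tert-butyldimethylsilyloxy)-5-methyl-2-[(1E,3E)-4-(tributylstannyl)buta-1,3-dien-1-yl]oxolane | C[C@H]1C[C@H](O[Si](C)(C)C(C)(C)C)[C@@H](/C=C/C=C/[Sn](CCCC)(CCCC)CCCC)O1 | intermediate
21 | (2R,3S,5S)-5-methyl-2-[(1E,3E)-4-(tributylstannyl)buta-1,3-dien-1-yl]oxolan-3-ol | C[C@H]1C[C@H](O)[C@@H](/C=C/C=C/[Sn](CCCC)(CCCC)CCCC)O1 | intermediate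
22 | methyl 4,6-diacetoxy-2-[(1Z,3E,5E)-2-bromo-6-[(2R,3S,5S)-3-hydroxy-5-methyloxolan-2-yl]hexa-1,3,5-trien-1-yl]-3-chlorobenzoate (not isolated) | C[C@H]1C[C@H](O)[C@@H](/C=C/C=C/C(Br)=C/c2c(Cl)c(OC(C)=O)cc(OC(C)=O)c2C(=O)OC)O1 | intermediate
23 | 5-chloro-3-[(1E,3E)-4-[(2R,3S,5S)-3-hydroxy-5-methyloxolan-2-yl]buta-1,3-dien-1-yl]-1-oxo-1H-isochromene-6,8-diyl diacetate | C[C@H]1C[C@H](O)[C@@H](/C=C/C=C/c2cc3c(Cl)c(OC(C)=O)cc(OC(C)=O)c3c(=O)o2)O1 | intermediate
24 | 5-chloro-6,8-dihydroxy-3-[(1E,3E)-4-[(2R,3S,5S)-3-hydroxy-5-methyloxolan-2-yl]buta-1,3-dien-1-yl]-1H-isochromen-1-one (CNP0086741.1) | C[C@H]1C[C@H](O)[C@@H](/C=C/C=C/c2cc3c(Cl)c(O)cc(O)c3c(=O)o2)O1 | target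

**Step count**

- Total step count: 16 (five for the ring A fragment, one for the tin reagent, eight for the ring C fragment, two from the union onward).
- Longest linear sequence: 10 steps (steps 7 to 16, from 2-deoxy-D-ribose).

**Steps most likely to fail**

1. Step 15.
   - Risk: the second oxidative addition at the hindered cis C–Br bond may be slow. Loss of HBr, a second Stille coupling, or thermal decay of the dienylstannane (protodestannylation, homocoupling) could then overtake ring closure.
   - Fallback, from 6 and 21 back to 23: the two events are separated and ring B is closed through an alkyne instead of a vinylpalladium species.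
   - Compounds 6 and 21 are coupled with Pd2(dba)3 and tris(4-methoxyphenyl)phosphine in the presence of iPr2NEt in DMF at 80 °C. Under these conditions bromotriene 22 loses HBr as it forms, which gives the dienyne methyl 4,6-diacetoxy-3-chloro-2-[(3E,5E)-6-[(2R,3S,5S)-3-hydroxy-5-methyloxolan-2-yl]hexa-3,5-dien-1-yn-1-yl]benzoate F1.
   - The dienyne is then cycloisomerised with catalytic AuCl3 in moist MeCN. The ester carbonyl oxygen adds 6-endo-dig to the gold-activated alkyne at C3, the alkyne carbon that is conjugated with the diene and remote from the electron-poor ring A. The methyl group leaves as methanol, which gives 23.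

2. Step 10.
   - Risk: facial selectivity of hydride delivery may be poor because the methyl group is small and the 2-deoxy ring is flexible. Proton loss from the oxocarbenium ion to enol ethers and loss of a silyl ether to BF3 are further risks.
   - Fallback, from 14 back to 16: the centre is set in the open chain by reagent control and the ring is closed by SN2 displacement.
   - The hydroxy ketone tautomer of 14 is reduced by Corey–Bakshi–Shibata reduction ((S)-Me-CBS, BH3·SMe2, THF) to (2R,3S,5R)-1,3-bis(tert-butyldimethylsilyloxy)hexane-2,5-diol F2.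
   - Mitsunobu cyclodehydration (PPh3, DIAD, THF) then activates the less hindered methyl carbinol. It is displaced with inversion by the C2 hydroxyl group, which gives 16 with the 5S centre.

3. Step 13.
   - Risk: conversion may be low or E-selectivity eroded with the stannyl gem-dichromium reagent. Protodestannylation during work-up and chromatography is a further risk.
   - Fallback, from 19 back to 20: the carbon atom and the tin atom are introduced separately.
   - Takai iodoolefination of 19 (CHI3, CrCl2, THF/dioxane, 0 °C) gives (2R,3S,5S)-3-(tert-butyldimethylsilyloxy)-2-[(1E,3E)-4-iodobuta-1,3-dien-1-yl]-5-methyloxolane F3.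
   - Palladium-catalysed stannylation with hexabutylditin (Bu3SnSnBu3, Pd(PPh3)4, toluene, 60 °C) then converts the iodide with retention of geometry into 20.

**Further compounds**

F1 | step 15 | methyl 4,6-diacetoxy-3-chloro-2-[(3E,5E)-6-[(2R,3S,5S)-3-hydroxy-5-methyloxolan-2-yl]hexa-3,5-dien-1-yn-1-yl]benzoate | C[C@H]1C[C@H](O)[C@@H](/C=C/C=C/C#Cc2c(Cl)c(OC(C)=O)cc(OC(C)=O)c2C(=O)OC)O1
F2 | step 10 | (2R,3S,5R)-1,3-bis(tert-butyldimethylsilyloxy)hexane-2,5-diol | C[C@@H](O)C[C@H](O[Si](C)(C)C(C)(C)C)[C@H](O)CO[Si](C)(C)C(C)(C)C
F3 | step 13 | (2R,3S,5S)-3-(tert-butyldimethylsilyloxy)-2-[(1E,3E)-4-iodobuta-1,3-dien-1-yl]-5-methyloxolane | C[C@H]1C[C@H](O[Si](C)(C)C(C)(C)C)[C@@H](/C=C/C=C/I)O1
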